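If you want to know how far the south-east and south-west flasks get in 3.0 h, you have two earlier runs that differ from them in the scavenger charge.

the same everywhere: substrate 0.20 M; free catalyst 0.32 mM

| flask | reagent | scavenger | remark | time |
|---|---|---|---|---|
| beta | 0.40 M | 0.081 M | run made earlier |  |
| epsilon | 0.40 M | 0.17 M | run made earlier |  |
| south-east | 0.400 M | 0.0600 M |  | 3.0 h |
| south-west | 0.400 M | 0.120 M |  | 3.0 h |

| run | time / h | substrate / % | product / % |
|---|---|---|---|
| beta | 0.417 | 74.9 | 24.2 |
| beta | 0.833 | 52.7 | 46.9 |
| beta | 1.33 | 30.9 | 68.6 |
| beta | 1.50 | 25.8 | 74.7 |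
| beta | 2.00 | 13.3 | 86.2 |
| beta | 2.50 | 5.9 | 94.5 |
| beta | 3.00 | 2.3 | 97.9 |
| epsilon | 0.250 | 85.2 | 15.5 |
| epsilon | 0.333 | 80.5 | 19.7 |
| epsilon | 0.500 | 70.2 | 29.4 |
| epsilon | 0.833 | 53.4 | 46.9 |
| epsilon | 1.33 | 31.3 | 68.8 |
| epsilon | 2.00 | 13.6 | 87.2 |
| epsilon | 3.00 | 3.2 | 97.9 |

(standard deviation of a reading: 0.5 percentage points)

- part of the substrate that has reacted at the end, south-east
- part of the substrate that has reacted at the end, south-west
- what raising the concentration of scavenger from its lowest to its highest value here does to the part of the substrate that has reacted (changes below 5 percentage points count as none) (it rises / it falls / no change)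



Lay the beta run over the epsilon run. Scavenger goes from 0.081 M to 0.17 M, yet substrate reads 52.7% against 53.4% at 0.833 h, within the scatter, so I read the rate as zero order in scavenger over that span. The beta decay is not first order: the apparent first-order constant reads 0.693 h⁻¹ over the first beta interval and is higher, 1.88 h⁻¹, over the last, which I read as the pattern of a Michaelis curve in substrate. So the beta curve starts steep, still holds near half of the substrate at 0.833 h, bends into a tail and runs toward zero substrate.

The quantity to carry is the start turnover frequency, substrate consumed per unit of catalyst charged per hour over that first interval, 376 h⁻¹. The charge asks for 625 turnovers, which at that pace would take 1.66 h, less than 3.0 h. The tail uses the remaining time, and at 3.00 h the runs show between 96.8% and 97.7% reacted. That span is my reckoning for both flasks, though south-east's scavenger lies below the tried range.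

The forecast gives 97.3% for south-east, 97.3% for south-west and, for the trend, no change, holding that “scavenger has no visible rate effect” between the two earlier runs.

The flasks give 97.8% in south-east and 97.8% in south-west, a change of 0 percentage points: no change.

    reagent + free catalyst ⇌ catalyst intermediate A (K = 69.0 L mol⁻¹, k = 4990 L mol⁻¹ min⁻¹)
    catalyst intermediate A ⇌ released group + catalyst intermediate B (K = 3.50 M, k = 1200 min⁻¹)
    catalyst intermediate B → catalyst intermediate C (k = 22.9 min⁻¹)
    substrate + catalyst intermediate C → catalyst intermediate D (k = 109 L mol⁻¹ min⁻¹)
    catalyst intermediate D → free catalyst + product (k = 16.5 min⁻¹)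
    reagent + released group ⇌ idle adduct, settled at all times (K = 610 L mol⁻¹)
    scavenger + released group → scavenged by-product (k = 0.314 L mol⁻¹ min⁻¹)
    2 catalyst intermediate B → spent catalyst (k = 10.7 L mol⁻¹ min⁻¹)

South-east still holds 82% of its scavenger, and its 611 turnovers in 3.0 h average 204 h⁻¹, lower than the carried 376 h⁻¹. The neighbouring flask is south-east with free catalyst cut to 8.0 × 10⁻⁵ M. The carried rate, scaled to that catalyst charge and held for the full 3.0 h, reckons 45.1% of its substrate reacted, and that flask gives 42.9%, which is less. Its substrate stands at 57.1% at 3.00 h.

Readings and results were generated by integration with made-up constants.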